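**Retrosynthetic overview**
1. Vidalol B ⇒ tribromo bis-salicylaldehyde. In each outer ring the C5–OH bond (aryl C–O) comes from a formyl group, and the new OH then directs the last Br to its para carbon, all in one flask (key step).
2. Tribromo bis-salicylaldehyde ⇒ bis-benzylated trihydroxybenzoic acid, by three C–Br bonds. The central Br replaces a CO2H placeholder, and each outer Br goes ortho to the only free OH.
3. Bis-benzylated acid ⇒ 2,4,6-trihydroxybenzoic acid plus two 5-(chloromethyl)salicylaldehyde units, by two aryl–CH2 bonds (Friedel–Crafts).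
4. No ring is built. Central ring A and outer rings B and C are bought as catalogue benzene derivatives, and bonds are made in the order C–C, then C–Br, then C–O with C–Br.

Assumption: the SMILES has no stereodescriptor and the molecule has no stereocentre or stable axis, so the target is one achiral compound and no step has to set configuration.

**Step 1**
Reactants: 1 2,4,6-trihydroxybenzoic acid (1.0 equiv); 2 5-(chloromethyl)-2-hydroxybenzaldehyde (2.05 equiv)
Product: 3 3,5-bis(3-formyl-4-hydroxybenzyl)-2,4,6-trihydroxybenzoic acid
Conditions: ZnCl2 (0.2 equiv), 1,4-dioxane, 25 to 40 °C, 3 h, 2 added in portions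
Reagents that add atoms: none
Why: Friedel–Crafts benzylation, in which ZnCl2 ionises the para-hydroxy-stabilised benzylic chloride and the two free carbons of 1 (each ortho/para to three OH groups) capture it, while CO2H blocks the third site against a third benzylation, O-alkylation is reversible, the formyl group keeps the rings of 2 too electron-poor to self-condense, and no stereocentre is formed.

**Step 2**
Reactants: 3 3,5-bis(3-formyl-4-hydroxybenzyl)-2,4,6-trihydroxybenzoic acid
Product: 4 2-bromo-4,6-bis(3-bromo-5-formyl-4-hydroxybenzyl)benzene-1,3,5-triol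
Conditions: Br2 (3.05 equiv), AcOH, 15 to 25 °C, 4 h; then H2O, filter
Reagents that add atoms: bromine, BrBr
Why: Electrophilic aromatic bromination with ipso-bromodecarboxylation, in which the carboxyl-bearing carbon of ring A loses CO2 irreversibly after Br+ attack (as salicylic acid does with bromine water), each outer ring reacts only at the one open position ortho to OH because the formyl group deactivates the rest, the HBr kept in solution reverses any ipso-bromo dienone on ring A, and no stereocentre is formed.

**Step 3 (key step)**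
Reactants: 4 2-bromo-4,6-bis(3-bromo-5-formyl-4-hydroxybenzyl)benzene-1,3,5-triol
Product: 7 vidalol B, via bis-formate 5 (not isolated), via tribromo bis-catechol 6 (not isolated)
Conditions: 35% aq H2O2 (2.3 equiv), H2SO4 (1.5 equiv), MeOH (0.25 M), 25 °C, 6 h; then 48% aq HBr (2.0 equiv), 35% aq H2O2 (2.5 equiv), 30 °C, 12 h, N2, dark
Reagents that add atoms: hydrogen peroxide, OO; hydrogen bromide, Br
Why: Proposed new method: a peroxide-relayed "bromo-Dakin" sequence in which acidic H2O2 adds to each hydrogen-bonded salicylaldehyde carbonyl to give a perhydrate whose Criegee-type 1,2-aryl shift (driven by the ortho OH, hardly affected by the meta Br) forms the aryl C–O bond as formate 5, methanolysis frees catechol 6, and only then is bromide dosed in as the limiting reagent so that the same acidic peroxide oxidises it slowly to Br2, which is taken up at the carbon para to the newly made OH (the position at which 5-bromovanillin also brominates), so the formyl-to-hydroxyl exchange switches an inert ring carbon into the most reactive one; the closest known reaction types are the acid-catalysed Dakin oxidation of hydroxybenzaldehydes and H2O2/HBr oxidative bromination of phenols, which have not been coupled in one flask nor shown on an unprotected polybrominated bis-salicylaldehyde with a free phloroglucinol core, and no stereocentre is formed.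

**Compound list**
1 | 2,4,6-trihydroxybenzoic acid | OC(=O)c1c(O)cc(O)cc1O | starting material
2 | 5-(chloromethyl)-2-hydroxybenzaldehyde | O=Cc1cc(CCl)ccc1O | starting material
3 | 3,5-bis(3-formyl-4-hydroxybenzyl)-2,4,6-trihydroxybenzoic acid | OC(=O)c1c(O)c(Cc2ccc(O)c(C=O)c2)c(O)c(Cc2ccc(O)c(C=O)c2)c1O | intermediate
4 | 2-bromo-4,6-bis(3-bromo-5-formyl-4-hydroxybenzyl)benzene-1,3,5-triol | Oc1c(Br)c(O)c(Cc2cc(Br)c(O)c(C=O)c2)c(O)c1Cc1cc(Br)c(O)c(C=O)c1 | intermediate
5 | 2-bromo-4,6-bis[3-bromo-5-(formyloxy)-4-hydroxybenzyl]benzene-1,3,5-triol (bis-formate) | Oc1c(Br)c(O)c(Cc2cc(Br)c(O)c(OC=O)c2)c(O)c1Cc1cc(Br)c(O)c(OC=O)c1 | intermediate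
6 | 2-bromo-4,6-bis(3-bromo-4,5-dihydroxybenzyl)benzene-1,3,5-triol (tribromo bis-catechol) | Oc1c(Br)c(O)c(Cc2cc(Br)c(O)c(O)c2)c(O)c1Cc1cc(Br)c(O)c(O)c1 | intermediate
7 | vidalol B, 2-bromo-4,6-bis(2,3-dibromo-4,5-dihydroxybenzyl)benzene-1,3,5-triol (achiral) | Oc1cc(Cc2c(O)c(Br)c(O)c(Cc3cc(O)c(O)c(Br)c3Br)c2O)c(Br)c(Br)c1O | target

**Totals**
Total step count: 3. Longest linear sequence: 3. No protecting groups are used.

**Steps most likely to fail (the route has three steps, ranked by risk)**

Step 3 (the proposed new step).
- Risks:
  - hydride rather than aryl migration, giving the acid or methyl ester;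
  - oxidation of the catechols to ortho-quinones by peroxide or Br2;
  - a third bromination at the remaining outer-ring CH;
  - ipso attack on ring A with loss of a benzyl arm.
- Fallback (known chemistry only): the catechol oxygens are bought with vanillin and uncovered by ether cleavage, so no late C–O bond is made. The fallback sets out from 1 and comes back to the route at 7. Vanillin is dibrominated (Br2, Fe powder, AcOH) to 2,3-dibromo-4-hydroxy-5-methoxybenzaldehyde F4. NaBH4 in MeOH reduces this to (2,3-dibromo-4-hydroxy-5-methoxyphenyl)methanol F5. Two equivalents of F5 benzylate 1 (ZnCl2, 1,4-dioxane, 40 °C) to 3,5-bis(2,3-dibromo-4-hydroxy-5-methoxybenzyl)-2,4,6-trihydroxybenzoic acid F6. NBS (1.0 equiv, MeCN, 0 °C) bromodecarboxylates it to 2-bromo-4,6-bis(2,3-dibromo-4-hydroxy-5-methoxybenzyl)benzene-1,3,5-triol F7. BBr3 (CH2Cl2, −78 °C to 25 °C) then cleaves both methyl ethers to give 7.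

Step 1.
- Risks:
  - acid-promoted loss of CO2 from 1 before both benzylations are done, which reopens a third site;
  - condensation of the aldehyde groups with the phloroglucinol nucleus under the HCl that is released.
- Fallback: the aldehyde is kept out of the C–C coupling and installed afterwards. The fallback sets out from 1 and comes back at 3. Compound 1 is benzylated with 4-hydroxybenzyl alcohol (2.05 equiv, ZnCl2, 1,4-dioxane, 40 °C) to 2,4,6-trihydroxy-3,5-bis(4-hydroxybenzyl)benzoic acid F1. Magnesium-mediated ortho-formylation (excess MgCl2, Et3N, paraformaldehyde, MeCN, reflux) then puts one CHO next to the OH of each outer ring. Ring A has no free carbon and is held as its stable carboxylate, so the product is 3.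

Step 2.
- Risks:
  - the fully substituted ring A stays more nucleophilic than the formyl-bearing outer rings, so ipso bromination there can end in debenzylation;
  - ipso attack para to an outer-ring OH can cut the CH2 bridge.
- Fallback: the outer-ring bromines are installed before the coupling, so ring A meets only one equivalent of Br+. The fallback sets out from 2 and comes back at 4. NBS (1.0 equiv, MeCN, 0 °C) converts 2 into 3-bromo-5-(chloromethyl)-2-hydroxybenzaldehyde F2. Two equivalents of F2 benzylate 1 under the step 1 conditions to 3,5-bis(3-bromo-5-formyl-4-hydroxybenzyl)-2,4,6-trihydroxybenzoic acid F3. NBS (1.0 equiv, MeCN, 0 °C) then exchanges CO2H for Br to give 4.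

**Further compounds**
F1 | step 1 | 2,4,6-trihydroxy-3,5-bis(4-hydroxybenzyl)benzoic acid | OC(=O)c1c(O)c(Cc2ccc(O)cc2)c(O)c(Cc2ccc(O)cc2)c1O
F2 | step 2 | 3-bromo-5-(chloromethyl)-2-hydroxybenzaldehyde | O=Cc1cc(CCl)cc(Br)c1O
F3 | step 2 | 3,5-bis(3-bromo-5-formyl-4-hydroxybenzyl)-2,4,6-trihydroxybenzoic acid | OC(=O)c1c(O)c(Cc2cc(Br)c(O)c(C=O)c2)c(O)c(Cc2cc(Br)c(O)c(C=O)c2)c1O
F4 | step 3 | 2,3-dibromo-4-hydroxy-5-methoxybenzaldehyde | O=Cc1cc(OC)c(O)c(Br)c1Br
F5 | step 3 | (2,3-dibromo-4-hydroxy-5-methoxyphenyl)methanol | OCc1cc(OC)c(O)c(Br)c1Br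
F6 | step 3 | 3,5-bis(2,3-dibromo-4-hydroxy-5-methoxybenzyl)-2,4,6-trihydroxybenzoic acid | OC(=O)c1c(O)c(Cc2cc(OC)c(O)c(Br)c2Br)c(O)c(Cc2cc(OC)c(O)c(Br)c2Br)c1O
F7 | step 3 | 2-bromo-4,6-bis(2,3-dibromo-4-hydroxy-5-methoxybenzyl)benzene-1,3,5-triol | Oc1c(Br)c(O)c(Cc2cc(OC)c(O)c(Br)c2Br)c(O)c1Cc1cc(OC)c(O)c(Br)c1Br
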